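**Retrosynthetic overview**
1. Target 41 ← 9‑OH/9‑OTBS α‑methylene lactone ← macrocyclic lactone 35 (acetylation, desilylation and α‑methylenation come last).
2. 35 ← seco bromo‑diene 33: the 14‑membered ring is closed last, at C6–C7, by an intramolecular B‑alkyl Suzuki–Miyaura coupling.
3. 33 ← key union at C12–C13: B‑alkyl Suzuki–Miyaura coupling of East lactone 17 (11 C: C1–C6, C13–C16) with West alkenyl iodide 31 (8 C: C7–C12).
4. East: chiral‑pool lactone 1 (the five‑membered ring is present from the start) → butenolide → anti vinyl‑cuprate addition (sets C1, trans to C2) → two Wittig olefinations, using ylide 14 made from bromoethane and ethyl formate.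
5. West: propargyl alcohol → carboalumination/bromination → enal → catalytic asymmetric propargylation (sets C9) → alkyne methylation → hydrozirconation/iodination.

Assumption: ring positions use cembrane numbering (C1 = ring CH carrying the lactone α‑carbon C15; C2 = O–CH; C3=C4, C7=C8, C11=C12 the ring alkenes; C9 the oxygenated carbon; C16 = lactone C=O; C17 = exocyclic CH2), and starting materials 1, 10, 12, 18 and 21 are taken as purchasable.

**East fragment**

Step 1
Reactants: 1 (R)-5-(hydroxymethyl)dihydrofuran-2(3H)-one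
Product: 2 (R)-5-{[(tert-butyldiphenylsilyl)oxy]methyl}dihydrofuran-2(3H)-one
Conditions: TBDPSCl, imidazole, DMF, 0 °C → rt
Reagents that add atoms: tert-butyl(chloro)diphenylsilane, CC(C)(C)[Si](Cl)(c1ccccc1)c1ccccc1
Why: Routine silyl ether protection of the primary alcohol, giving a bulky group that later shields one face of the butenolide.

Step 2
Reactants: 2 (R)-5-{[(tert-butyldiphenylsilyl)oxy]methyl}dihydrofuran-2(3H)-one
Product: 6 (R)-5-{[(tert-butyldiphenylsilyl)oxy]methyl}furan-2(5H)-one, via lithium enolate 3 (not isolated), via phenylselanyl lactone 4 (not isolated), via selenoxide 5 (not isolated)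
Conditions: LDA, THF, −78 °C; PhSeBr; then H2O2, pyridine, CH2Cl2, 0 °C → rt
Reagents that add atoms: none
Why: α‑Selenenylation of the lactone enolate followed by selenoxide syn‑elimination gives the butenolide without touching the C5 stereocentre.

Step 3
Reactants: 6 (R)-5-{[(tert-butyldiphenylsilyl)oxy]methyl}furan-2(5H)-one
Product: 8 (4S,5R)-5-{[(tert-butyldiphenylsilyl)oxy]methyl}-4-vinyldihydrofuran-2(3H)-one, via silyl ketene acetal 7 (not isolated)
Conditions: CH2=CHMgBr, CuBr·SMe2 (10 mol %), TMSCl, THF, −78 °C; aq. NH4Cl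
Reagents that add atoms: vinylmagnesium bromide, C=C[Mg]Br
Why: Copper‑catalysed conjugate addition of the vinyl Grignard reagent occurs anti to the C5 CH2OTBDPS group and so sets the 4S centre (C1 of the target) trans to C5.

Step 4
Reactants: 8 (4S,5R)-5-{[(tert-butyldiphenylsilyl)oxy]methyl}-4-vinyldihydrofuran-2(3H)-one
Product: 9 (4S,5R)-5-(hydroxymethyl)-4-vinyldihydrofuran-2(3H)-one
Conditions: TBAF, AcOH, THF, 0 °C → rt
Reagents that add atoms: none
Why: Fluoride desilylation, buffered with acetic acid so that the alkoxide cannot translactonise or epimerise the lactone.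

Step 5
Reactants: 10 bromoethane
Product: 11 ethyltriphenylphosphonium bromide
Conditions: PPh3, toluene, 100 °C (sealed tube)
Reagents that add atoms: triphenylphosphine, c1ccc(cc1)P(c1ccccc1)c1ccccc1
Why: SN2 quaternisation of triphenylphosphine by the primary bromide.

Step 6
Reactants: 11 ethyltriphenylphosphonium bromide; 12 ethyl formate
Product: 14 2-(triphenylphosphoranylidene)propanal, via ethylidenetriphenylphosphorane 13 (not isolated)
Conditions: KOt-Bu, THF, 0 °C; then HCO2Et, 0 °C → rt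
Reagents that add atoms: none
Why: C‑formylation of the non‑stabilised ylide by the formate ester, after which the released ethoxide deprotonates the acylphosphonium ion to give the stabilised formyl ylide.

Step 7
Reactants: 9 (4S,5R)-5-(hydroxymethyl)-4-vinyldihydrofuran-2(3H)-one; 14 2-(triphenylphosphoranylidene)propanal
Product: 16 (E)-2-methyl-3-[(2R,3S)-5-oxo-3-vinyltetrahydrofuran-2-yl]prop-2-enal, via aldehyde 15 (not isolated)
Conditions: Dess–Martin periodinane, CH2Cl2, 0 °C → rt; then 14, 40 °C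
Reagents that add atoms: none
Why: One‑pot Dess–Martin oxidation and Wittig olefination, in which the stabilised ylide gives the (E)-trisubstituted C3=C4 enal and the labile α‑oxy aldehyde is never isolated.

Step 8
Reactants: 16 (E)-2-methyl-3-[(2R,3S)-5-oxo-3-vinyltetrahydrofuran-2-yl]prop-2-enal
Product: 17 (4S,5R)-5-[(1E)-2-methylbuta-1,3-dien-1-yl]-4-vinyldihydrofuran-2(3H)-one
Conditions: Ph3PCH3Br, KHMDS, THF, −78 → 0 °C
Reagents that add atoms: methyltriphenylphosphonium bromide, C[P+](c1ccccc1)(c1ccccc1)c1ccccc1.[Br-]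
Why: Wittig methylenation of the enal, which reacts far faster than the lactone carbonyl, installs C6 as the terminus of a 1,3‑diene.

**West fragment**

Step 9
Reactants: 18 3-bromoprop-1-yne (propargyl bromide)
Product: 20 4,4,5,5-tetramethyl-2-(propa-1,2-dien-1-yl)-1,3,2-dioxaborolane (allenylboronic acid pinacol ester), via allenylmagnesium bromide 19 (not isolated)
Conditions: Mg, HgCl2 (1 mol %), Et2O, 0 °C; i-PrOBpin, −78 °C → rt; HCl/Et2O
Reagents that add atoms: 2-isopropoxy-4,4,5,5-tetramethyl-1,3,2-dioxaborolane, CC(C)OB1OC(C)(C)C(C)(C)O1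
Why: Grignard formation from propargyl bromide gives the allenyl magnesium species, and borylation with the alkoxyboronate gives the allenylboronate.

Step 10
Reactants: 21 prop-2-yn-1-ol
Product: 23 (E)-3-bromo-2-methylprop-2-en-1-ol, via alkenylalane 22 (not isolated)
Conditions: AlMe3 (3 equiv), Cp2ZrCl2 (25 mol %), CH2Cl2, 0 °C → rt; NBS, THF, −30 → 0 °C
Reagents that add atoms: trimethylaluminium, C[Al](C)C; N-bromosuccinimide, O=C1CCC(=O)N1Br
Why: Negishi zirconium‑catalysed syn‑carboalumination places methyl on the internal and aluminium on the terminal alkyne carbon, and bromodealumination with retention gives the (E)-alkenyl bromide.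

Step 11
Reactants: 23 (E)-3-bromo-2-methylprop-2-en-1-ol
Product: 24 (E)-3-bromo-2-methylprop-2-enal
Conditions: MnO2, CH2Cl2, rt (volatile; used as a solution)
Reagents that add atoms: none
Why: Chemoselective allylic oxidation that leaves the alkenyl bromide and its geometry intact.

Step 12
Reactants: 24 (E)-3-bromo-2-methylprop-2-enal; 20 allenylboronic acid pinacol ester
Product: 26 (3S,1E)-1-bromo-2-methylhex-1-en-5-yn-3-ol, via pinacol borate ester 25 (not isolated)
Conditions: (S)-3,3'-bis(2,4,6-triisopropylphenyl)-1,1'-binaphthyl-2,2'-diyl hydrogen phosphate [(S)-TRIP, 5 mol %], 4 Å MS, toluene, −20 °C; aq. work-up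
Reagents that add atoms: none
Why: Chiral‑phosphoric‑acid‑catalysed asymmetric propargylation (SE2' allenylboration through a closed chair transition state), in which the (S)-catalyst delivers the propargyl group to the si face of the aldehyde and sets the S carbinol (C9).

Step 13
Reactants: 26 (3S,1E)-1-bromo-2-methylhex-1-en-5-yn-3-ol
Product: 27 tert-butyl{[(3S,1E)-1-bromo-2-methylhex-1-en-5-yn-3-yl]oxy}dimethylsilane
Conditions: TBSCl, imidazole, DMF, rt
Reagents that add atoms: tert-butyldimethylsilyl chloride, CC(C)(C)[Si](C)(C)Cl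
Why: Silyl ether protection of the secondary allylic alcohol for the base, hydride and coupling steps that follow.

Step 14
Reactants: 27 tert-butyl{[(3S,1E)-1-bromo-2-methylhex-1-en-5-yn-3-yl]oxy}dimethylsilane
Product: 29 tert-butyl{[(3S,1E)-1-bromo-2-methylhept-1-en-5-yn-3-yl]oxy}dimethylsilane, via lithium acetylide 28 (not isolated)
Conditions: LDA, THF, −78 °C; MeI, DMPU, −78 → 0 °C
Reagents that add atoms: iodomethane, CI
Why: Deprotonation of the terminal alkyne with an amide base (no halogen–metal exchange at the alkenyl bromide) and SN2 methylation of the acetylide give the 2‑alkyne.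

Step 15
Reactants: 29 tert-butyl{[(3S,1E)-1-bromo-2-methylhept-1-en-5-yn-3-yl]oxy}dimethylsilane
Product: 31 tert-butyl{[(3S,1E,5E)-1-bromo-6-iodo-2-methylhepta-1,5-dien-3-yl]oxy}dimethylsilane, via alkenylzirconocene chloride 30 (not isolated)
Conditions: Cp2Zr(H)Cl (2.5 equiv), THF, rt → 40 °C; I2, 0 °C
Reagents that add atoms: iodine, II
Why: Schwartz hydrozirconation is a syn addition that, with excess reagent, equilibrates zirconium to the less hindered methyl‑bearing alkyne carbon, and iodinolysis with retention gives the (E)-2-iodo-2-alkene (C11=C12).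

**Union and endgame**

Step 16
Reactants: 17 (4S,5R)-5-[(1E)-2-methylbuta-1,3-dien-1-yl]-4-vinyldihydrofuran-2(3H)-one; 31 tert-butyl{[(3S,1E,5E)-1-bromo-6-iodo-2-methylhepta-1,5-dien-3-yl]oxy}dimethylsilane
Product: 33 (4R,5R)-4-[(3E,6S,7E)-8-bromo-6-[(tert-butyldimethylsilyl)oxy]-3,7-dimethylocta-3,7-dien-1-yl]-5-[(1E)-2-methylbuta-1,3-dien-1-yl]dihydrofuran-2(3H)-one, via alkyl-9-BBN 32 (not isolated)
Conditions: 9-BBN (1.05 equiv), THF, 0 °C → rt; then 31, Pd(dppf)Cl2 (5 mol %), AsPh3, Cs2CO3, DMF/THF/H2O, rt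
Reagents that add atoms: none
Why: B‑alkyl Suzuki–Miyaura coupling, in which 9‑BBN hydroborates the isolated vinyl group much faster than the conjugated diene and zerovalent palladium inserts into C–I in preference to C–Br, joins C13 to C12 with retention of the (E)-alkene.

Step 17
Reactants: 33 (the seco bromo-diene from step 16)
Product: 35 (1R,2R,9S,3E,7E,11E)-9-[(tert-butyldimethylsilyl)oxy]cembra-3,7,11-trien-16,2-olide, via alkyl-9-BBN 34 (not isolated)
Conditions: 9-BBN (2 equiv), THF, rt → 40 °C; then syringe-pump addition to Pd(dppf)Cl2 (20 mol %), AsPh3, Cs2CO3, DMF/THF/H2O, 50 °C, 1 mM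
Reagents that add atoms: none
Why: Intramolecular B‑alkyl Suzuki–Miyaura macrocyclisation under high dilution, in which 9‑BBN hydroborates the only remaining terminal alkene and coupling with the alkenyl bromide closes the 14‑membered ring at C6–C7 with retention of geometry and no new stereocentre.

Step 18
Reactants: 35 (1R,2R,9S,3E,7E,11E)-9-[(tert-butyldimethylsilyl)oxy]cembra-3,7,11-trien-16,2-olide
Product: 37 (1R,2R,9S,3E,7E,11E)-9-[(tert-butyldimethylsilyl)oxy]-17-(dimethylamino)cembra-3,7,11-trien-16,2-olide (C15 epimers), via lithium enolate 36 (not isolated)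
Conditions: LDA, THF, −78 °C; CH2=NMe2+ I−, −78 °C → rt
Reagents that add atoms: N,N-dimethylmethyleneiminium iodide (Eschenmoser's salt), C=[N+](C)C.[I-]
Why: Mannich reaction of the lactone lithium enolate with Eschenmoser's salt, where the new C15 centre does not matter because it becomes sp2 in the next step.

Step 19
Reactants: 37 (the Mannich base from step 18)
Product: 39 (1R,2S,9S,3E,7E,11E)-9-[(tert-butyldimethylsilyl)oxy]cembra-3,7,11,15(17)-tetraen-16,2-olide, via ammonium iodide 38 (not isolated)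
Conditions: MeI, MeOH, rt; then NaHCO3 (aq.), CH2Cl2, rt
Reagents that add atoms: none
Why: Exhaustive N‑methylation followed by mild base‑induced β‑elimination of trimethylamine gives the exocyclic α‑methylene lactone.

Step 20
Reactants: 39 (1R,2S,9S,3E,7E,11E)-9-[(tert-butyldimethylsilyl)oxy]cembra-3,7,11,15(17)-tetraen-16,2-olide
Product: 40 (1R,2S,9S,3E,7E,11E)-9-hydroxycembra-3,7,11,15(17)-tetraen-16,2-olide
Conditions: HF·pyridine, pyridine, THF, 0 °C → rt
Reagents that add atoms: none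
Why: Acidic fluoride desilylation, chosen over basic TBAF to spare the Michael‑acceptor lactone.

Step 21
Reactants: 40 (1R,2S,9S,3E,7E,11E)-9-hydroxycembra-3,7,11,15(17)-tetraen-16,2-olide
Product: 41 (1R,2S,9S,3E,7E,11E)-9-acetoxycembra-3,7,11,15(17)-tetraen-16,2-olide (CNP0129197.2)
Conditions: Ac2O, pyridine, CH2Cl2, 0 °C → rt
Reagents that add atoms: acetic anhydride, CC(=O)OC(C)=O
Why: Acetylation of the secondary allylic alcohol with retention at C9 gives the target.

**Compound list**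
1 | (R)-5-(hydroxymethyl)dihydrofuran-2(3H)-one | O=C1CC[C@H](CO)O1 | starting material
2 | (R)-5-{[(tert-butyldiphenylsilyl)oxy]methyl}dihydrofuran-2(3H)-one | O=C1CC[C@H](CO[Si](c2ccccc2)(c2ccccc2)C(C)(C)C)O1 | intermediate
3 | lithium enolate of 2 | [Li]OC1=CC[C@H](CO[Si](c2ccccc2)(c2ccccc2)C(C)(C)C)O1 | intermediate (not isolated)
4 | (5R)-5-{[(tert-butyldiphenylsilyl)oxy]methyl}-3-(phenylselanyl)dihydrofuran-2(3H)-one (C3 epimers) | O=C1C([Se]c2ccccc2)C[C@H](CO[Si](c2ccccc2)(c2ccccc2)C(C)(C)C)O1 | intermediate (not isolated)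
5 | selenoxide of 4, (5R)-5-{[(tert-butyldiphenylsilyl)oxy]methyl}-3-(phenylseleninyl)dihydrofuran-2(3H)-one | O=C1C([Se](=O)c2ccccc2)C[C@H](CO[Si](c2ccccc2)(c2ccccc2)C(C)(C)C)O1 | intermediate (not isolated)
6 | (R)-5-{[(tert-butyldiphenylsilyl)oxy]methyl}furan-2(5H)-one | O=C1C=C[C@H](CO[Si](c2ccccc2)(c2ccccc2)C(C)(C)C)O1 | intermediate
7 | trimethylsilyl ketene acetal of 8 (2-trimethylsilyloxy-4,5-dihydrofuran form, ring stereocentres as in 8) | C[Si](C)(C)OC1=C[C@@H](C=C)[C@H](CO[Si](c2ccccc2)(c2ccccc2)C(C)(C)C)O1 | intermediate (not isolated)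
8 | (4S,5R)-5-{[(tert-butyldiphenylsilyl)oxy]methyl}-4-vinyldihydrofuran-2(3H)-one | O=C1C[C@@H](C=C)[C@H](CO[Si](c2ccccc2)(c2ccccc2)C(C)(C)C)O1 | intermediate
9 | (4S,5R)-5-(hydroxymethyl)-4-vinyldihydrofuran-2(3H)-one | O=C1C[C@@H](C=C)[C@H](CO)O1 | intermediate
10 | bromoethane | CCBr | starting material
11 | ethyltriphenylphosphonium bromide | CC[P+](c1ccccc1)(c1ccccc1)c1ccccc1.[Br-] | intermediate
12 | ethyl formate | CCOC=O | starting material
13 | ethylidenetriphenylphosphorane | CC=P(c1ccccc1)(c1ccccc1)c1ccccc1 | intermediate (not isolated)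
14 | 2-(triphenylphosphoranylidene)propanal | CC(C=O)=P(c1ccccc1)(c1ccccc1)c1ccccc1 | intermediate
15 | (2R,3S)-5-oxo-3-vinyltetrahydrofuran-2-carbaldehyde | O=C1C[C@@H](C=C)[C@H](C=O)O1 | intermediate (not isolated)
16 | (E)-2-methyl-3-[(2R,3S)-5-oxo-3-vinyltetrahydrofuran-2-yl]prop-2-enal | O=C1C[C@@H](C=C)[C@H](/C=C(\C)C=O)O1 | intermediate
17 | (4S,5R)-5-[(1E)-2-methylbuta-1,3-dien-1-yl]-4-vinyldihydrofuran-2(3H)-one | O=C1C[C@@H](C=C)[C@H](/C=C(\C)C=C)O1 | intermediate
18 | 3-bromoprop-1-yne | C#CCBr | starting material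
19 | allenylmagnesium bromide | C=C=C[Mg]Br | intermediate (not isolated)
20 | 4,4,5,5-tetramethyl-2-(propa-1,2-dien-1-yl)-1,3,2-dioxaborolane | C=C=CB1OC(C)(C)C(C)(C)O1 | intermediate
21 | prop-2-yn-1-ol | C#CCO | starting material
22 | (E)-alkenylalane, dimethylaluminium alkoxide of (E)-3-(dimethylalumanyl)-2-methylprop-2-en-1-ol | C[Al](C)/C=C(\C)CO[Al](C)C | intermediate (not isolated)
23 | (E)-3-bromo-2-methylprop-2-en-1-ol | Br/C=C(\C)CO | intermediate
24 | (E)-3-bromo-2-methylprop-2-enal | Br/C=C(\C)C=O | intermediate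
25 | pinacol borate ester of 26 | Br/C=C(\C)[C@@H](OB1OC(C)(C)C(C)(C)O1)CC#C | intermediate (not isolated)
26 | (3S,1E)-1-bromo-2-methylhex-1-en-5-yn-3-ol | Br/C=C(\C)[C@@H](O)CC#C | intermediate
27 | tert-butyl{[(3S,1E)-1-bromo-2-methylhex-1-en-5-yn-3-yl]oxy}dimethylsilane | Br/C=C(\C)[C@@H](O[Si](C)(C)C(C)(C)C)CC#C | intermediate
28 | lithium acetylide of 27 | Br/C=C(\C)[C@@H](O[Si](C)(C)C(C)(C)C)CC#C[Li] | intermediate (not isolated)
29 | tert-butyl{[(3S,1E)-1-bromo-2-methylhept-1-en-5-yn-3-yl]oxy}dimethylsilane | Br/C=C(\C)[C@@H](O[Si](C)(C)C(C)(C)C)CC#CC | intermediate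
30 | (E)-alkenylzirconocene chloride from 29 (Zr on C6, cis to H-5) | Br/C=C(\C)[C@@H](O[Si](C)(C)C(C)(C)C)C/C=C(\C)[Zr](Cl)(C1C=CC=C1)C1C=CC=C1 | intermediate (not isolated)
31 | tert-butyl{[(3S,1E,5E)-1-bromo-6-iodo-2-methylhepta-1,5-dien-3-yl]oxy}dimethylsilane | Br/C=C(\C)[C@@H](O[Si](C)(C)C(C)(C)C)C/C=C(\C)I | intermediate
32 | B-alkyl-9-BBN adduct of 17 (boron on the terminal carbon of the former vinyl group) | O=C1C[C@@H](CCB2C3CCCC2CCC3)[C@H](/C=C(\C)C=C)O1 | intermediate (not isolated)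
33 | (4R,5R)-4-[(3E,6S,7E)-8-bromo-6-[(tert-butyldimethylsilyl)oxy]-3,7-dimethylocta-3,7-dien-1-yl]-5-[(1E)-2-methylbuta-1,3-dien-1-yl]dihydrofuran-2(3H)-one | O=C1C[C@@H](CC/C(C)=C/C[C@H](O[Si](C)(C)C(C)(C)C)/C(C)=C/Br)[C@H](/C=C(\C)C=C)O1 | intermediate
34 | B-alkyl-9-BBN adduct of 33 (boron on the terminal diene carbon, C6) | O=C1C[C@@H](CC/C(C)=C/C[C@H](O[Si](C)(C)C(C)(C)C)/C(C)=C/Br)[C@H](/C=C(\C)CCB2C3CCCC2CCC3)O1 | intermediate (not isolated)
35 | (1R,2R,9S,3E,7E,11E)-9-[(tert-butyldimethylsilyl)oxy]cembra-3,7,11-trien-16,2-olide | C1C(=O)O[C@H]2/C=C(\C)CC/C=C(\C)[C@@H](O[Si](C)(C)C(C)(C)C)C/C=C(\C)CC[C@H]12 | intermediate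
36 | lithium enolate of 35 | C1=C(O[Li])O[C@H]2/C=C(\C)CC/C=C(\C)[C@@H](O[Si](C)(C)C(C)(C)C)C/C=C(\C)CC[C@H]12 | intermediate (not isolated)
37 | (1R,2R,9S,3E,7E,11E)-9-[(tert-butyldimethylsilyl)oxy]-17-(dimethylamino)cembra-3,7,11-trien-16,2-olide (C15 epimers) | CN(C)CC1C(=O)O[C@H]2/C=C(\C)CC/C=C(\C)[C@@H](O[Si](C)(C)C(C)(C)C)C/C=C(\C)CC[C@H]12 | intermediate
38 | trimethylammonium iodide of 37 | C[N+](C)(C)CC1C(=O)O[C@H]2/C=C(\C)CC/C=C(\C)[C@@H](O[Si](C)(C)C(C)(C)C)C/C=C(\C)CC[C@H]12.[I-] | intermediate (not isolated)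
39 | (1R,2S,9S,3E,7E,11E)-9-[(tert-butyldimethylsilyl)oxy]cembra-3,7,11,15(17)-tetraen-16,2-olide | C=C1C(=O)O[C@H]2/C=C(\C)CC/C=C(\C)[C@@H](O[Si](C)(C)C(C)(C)C)C/C=C(\C)CC[C@H]12 | intermediate
40 | (1R,2S,9S,3E,7E,11E)-9-hydroxycembra-3,7,11,15(17)-tetraen-16,2-olide | C=C1C(=O)O[C@H]2/C=C(\C)CC/C=C(\C)[C@@H](O)C/C=C(\C)CC[C@H]12 | intermediate
41 | (1R,2S,9S,3E,7E,11E)-9-acetoxycembra-3,7,11,15(17)-tetraen-16,2-olide | C=C1C(=O)O[C@H]2/C=C(\C)CC/C=C(\C)[C@@H](OC(C)=O)C/C=C(\C)CC[C@H]12 | target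

**Step count**
Total: 21 steps.
Longest linear sequence: 12 steps (1 → 41 through steps 1–4, 7, 8 and 16–21; the West branch, steps 10–15 then 16–21, is equally long).

**Three steps most likely to fail**

Step 16 (union). Three selectivities must hold at once: 9‑BBN must take the isolated vinyl group and leave the terminal alkene of the diene, palladium must insert into C–I and not C–Br, and the dienyl‑allylic lactone must survive zerovalent palladium. The fallback sets out from 16 and returns at 33; it builds the diene only after the union. Luche reduction of 16 (NaBH4, CeCl3·7H2O, MeOH, −40 °C) gives the allylic alcohol F1, and TESCl/imidazole gives the triethylsilyl ether F2, which now holds a single terminal alkene. Hydroboration with 9‑BBN gives the alkylborane F3, which is coupled in the same flask with 31 (Pd(dppf)Cl2, AsPh3, Cs2CO3, DMF/THF/H2O) to the protected seco compound F4. PPTS in MeOH removes only the primary triethylsilyl ether to give the allylic alcohol F5, MnO2 gives the enal F6, and Wittig methylenation (Ph3PCH3Br, KHMDS) delivers 33.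

Step 17 (macrocyclisation). Hydroboration of the conjugated diene terminus is slow, the hindered alkenyl bromide adds to palladium sluggishly, oligomers compete, and warm aqueous carbonate can open the lactone. The fallback sets out from 33 and returns at 35; it replaces the boron/aqueous‑base closure by an anhydrous organozinc closure from an isolated iodide. Hydroboration of 33 to 34 and oxidation with NaBO3·4H2O gives the primary alcohol F7, and I2/PPh3/imidazole gives the homoallylic iodide F8. Zinc insertion (Zn dust, LiCl, THF, 40 °C; the alkenyl bromide is inert) gives the alkylzinc iodide F9. This is added slowly to Pd(t-Bu3P)2 in THF/NMP at 50 °C under high dilution for an intramolecular Negishi coupling to 35.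

Step 12 (asymmetric propargylation). The α‑branched, volatile β‑bromo enal may give low conversion or insufficient enantioselectivity under phosphoric acid catalysis. The fallback sets out from 24 and returns at 26; it replaces asymmetric catalysis by resolution. Barbier propargylation of 24 with 18 (Zn dust, THF/sat. aq. NH4Cl, 0 °C) gives the racemic alcohol F10. Kinetic resolution with Amano lipase PS (Burkholderia cepacia lipase) and vinyl acetate in hexane/MTBE acylates the R enantiomer to the acetate F11. Unreacted (S)-alcohol 26 is recovered by chromatography (maximum 50 %).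

**Further compounds**
F1 | step 16 | (4S,5R)-5-[(1E)-3-hydroxy-2-methylprop-1-en-1-yl]-4-vinyldihydrofuran-2(3H)-one | O=C1C[C@@H](C=C)[C@H](/C=C(\C)CO)O1
F2 | step 16 | (4S,5R)-5-[(1E)-2-methyl-3-[(triethylsilyl)oxy]prop-1-en-1-yl]-4-vinyldihydrofuran-2(3H)-one | O=C1C[C@@H](C=C)[C@H](/C=C(\C)CO[Si](CC)(CC)CC)O1
F3 | step 16 | B-alkyl-9-BBN adduct of F2 (boron on the terminal carbon of the former vinyl group) | O=C1C[C@@H](CCB2C3CCCC2CCC3)[C@H](/C=C(\C)CO[Si](CC)(CC)CC)O1
F4 | step 16 | (4R,5R)-4-[(3E,6S,7E)-8-bromo-6-[(tert-butyldimethylsilyl)oxy]-3,7-dimethylocta-3,7-dien-1-yl]-5-[(1E)-2-methyl-3-[(triethylsilyl)oxy]prop-1-en-1-yl]dihydrofuran-2(3H)-one | O=C1C[C@@H](CC/C(C)=C/C[C@H](O[Si](C)(C)C(C)(C)C)/C(C)=C/Br)[C@H](/C=C(\C)CO[Si](CC)(CC)CC)O1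
F5 | step 16 | (4R,5R)-4-[(3E,6S,7E)-8-bromo-6-[(tert-butyldimethylsilyl)oxy]-3,7-dimethylocta-3,7-dien-1-yl]-5-[(1E)-3-hydroxy-2-methylprop-1-en-1-yl]dihydrofuran-2(3H)-one | O=C1C[C@@H](CC/C(C)=C/C[C@H](O[Si](C)(C)C(C)(C)C)/C(C)=C/Br)[C@H](/C=C(\C)CO)O1
F6 | step 16 | (E)-3-{(2R,3R)-3-[(3E,6S,7E)-8-bromo-6-[(tert-butyldimethylsilyl)oxy]-3,7-dimethylocta-3,7-dien-1-yl]-5-oxotetrahydrofuran-2-yl}-2-methylprop-2-enal | O=C1C[C@@H](CC/C(C)=C/C[C@H](O[Si](C)(C)C(C)(C)C)/C(C)=C/Br)[C@H](/C=C(\C)C=O)O1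
F7 | step 17 | (4R,5R)-4-[(3E,6S,7E)-8-bromo-6-[(tert-butyldimethylsilyl)oxy]-3,7-dimethylocta-3,7-dien-1-yl]-5-[(1E)-4-hydroxy-2-methylbut-1-en-1-yl]dihydrofuran-2(3H)-one | O=C1C[C@@H](CC/C(C)=C/C[C@H](O[Si](C)(C)C(C)(C)C)/C(C)=C/Br)[C@H](/C=C(\C)CCO)O1
F8 | step 17 | (4R,5R)-4-[(3E,6S,7E)-8-bromo-6-[(tert-butyldimethylsilyl)oxy]-3,7-dimethylocta-3,7-dien-1-yl]-5-[(1E)-4-iodo-2-methylbut-1-en-1-yl]dihydrofuran-2(3H)-one | O=C1C[C@@H](CC/C(C)=C/C[C@H](O[Si](C)(C)C(C)(C)C)/C(C)=C/Br)[C@H](/C=C(\C)CCI)O1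
F9 | step 17 | alkylzinc iodide from F8 (Zn on C6) | O=C1C[C@@H](CC/C(C)=C/C[C@H](O[Si](C)(C)C(C)(C)C)/C(C)=C/Br)[C@H](/C=C(\C)CC[Zn]I)O1
F10 | step 12 | racemic (E)-1-bromo-2-methylhex-1-en-5-yn-3-ol | Br/C=C(\C)C(O)CC#C
F11 | step 12 | (3R,1E)-1-bromo-2-methylhex-1-en-5-yn-3-yl acetate | Br/C=C(\C)[C@H](OC(C)=O)CC#C
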